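**Retrosynthetic overview**
1. The target, (3R,3'R,6'R)-7,8-didehydro-β,ε-carotene-3,3'-diol, is cut at the C10'–C11' σ-bond into a C13 ε-ring terminal enyne (16) and a C26 hexaenynyl iodide (10). The forward union is a one-pot Zr-catalysed methylalumination / Pd–Zn alkenyl–alkenyl coupling, followed by desilylation.
2. Enabling feature: the C19' methyl on C9' lies syn to C11' across the E-C9'=C10' bond that flanks the C10'–C11' bond. This is the imprint of a syn Me–Al addition to a C9'≡C10'–H alkyne, so C10' is generated as the nucleophile in the flask and the C19' methyl arrives in the same operation.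
3. C26 iodide 10: Takai iodo-olefination (adds C11') of the C25 aldehyde 9, which comes from a Wittig reaction (C11=C12) of the acetylenic C15 phosphonium salt 7 with C10-dialdehyde 8. Salt 7 comes from a Sonogashira coupling (C6–C7) of the actinol-derived vinyl triflate 3 with enynol 4.
4. C13 enyne 16: (R)-α-ionone → terminal alkyne (enol phosphate elimination) → allylic C–H oxidation at C3' → CBS reduction (sets 3'R) → TBS ether.
5. Ring order: no ring is built. The β-ring (C3 stereocentre) is bought as (4R,6R)-actinol and the ε-ring (C6' stereocentre) as (R)-α-ionone.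

Key step: step 12

Assumption: (4R,6R)-actinol (1), all-E C10-dialdehyde (8) and enantiopure (R)-α-ionone (11) are taken as purchasable; Cp2ZrCl2 and ZnCl2 are used sub-stoichiometrically in step 12. Locants such as C9', C10' follow carotenoid numbering.

**Step 1**
Reactants: 1 (4R,6R)-4-hydroxy-2,2,6-trimethylcyclohexan-1-one (actinol)
Product: 2 (4R,6R)-4-[(tert-butyldimethylsilyl)oxy]-2,2,6-trimethylcyclohexan-1-one
Conditions: TBSCl, imidazole, DMF, rt
Reagents that add atoms: tert-butyldimethylsilyl chloride, CC(C)(C)[Si](C)(C)Cl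
Why: Standard silylation of a secondary alcohol with TBSCl/imidazole, which masks the hydroxyl for the enolate and organoaluminium chemistry ahead and touches no stereocentre.

**Step 2**
Reactants: 2 (4R,6R)-4-[(tert-butyldimethylsilyl)oxy]-2,2,6-trimethylcyclohexan-1-one
Product: 3 (4R)-4-[(tert-butyldimethylsilyl)oxy]-2,6,6-trimethylcyclohex-1-en-1-yl trifluoromethanesulfonate
Conditions: LDA, THF, −78 °C; then PhNTf2, −78 °C → rt
Reagents that add atoms: N-phenylbis(trifluoromethanesulfonimide), O=S(=O)(N(c1ccccc1)S(=O)(=O)C(F)(F)F)C(F)(F)F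
Why: Enol triflate formation, in which the ketone can enolise only toward the methyl-bearing carbon (the other α-carbon is quaternary), so one tetrasubstituted vinyl triflate should form; the methyl-bearing stereocentre is deliberately erased and the silyloxy carbon is untouched.

**Step 3**
Reactants: 3 (4R)-4-[(tert-butyldimethylsilyl)oxy]-2,6,6-trimethylcyclohex-1-en-1-yl trifluoromethanesulfonate; 4 (2E)-3-methylpent-2-en-4-yn-1-ol
Product: 5 (2E)-5-[(4R)-4-[(tert-butyldimethylsilyl)oxy]-2,6,6-trimethylcyclohex-1-en-1-yl]-3-methylpent-2-en-4-yn-1-ol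
Conditions: Pd(PPh3)4 (5 mol%), CuI (10 mol%), i-Pr2NH, THF, rt → 40 °C
Reagents that add atoms: none
Why: Sonogashira coupling of a cyclohexenyl triflate with a terminal alkyne forms the C6–C7 bond and carries the E-geometry of 4 (the future 9E bond) through unchanged; the free primary alcohol is tolerated.

**Step 4**
Reactants: 5 (2E)-5-[(4R)-4-[(tert-butyldimethylsilyl)oxy]-2,6,6-trimethylcyclohex-1-en-1-yl]-3-methylpent-2-en-4-yn-1-ol
Product: 6 {[(1R)-4-[(3E)-5-bromo-3-methylpent-3-en-1-yn-1-yl]-3,5,5-trimethylcyclohex-3-en-1-yl]oxy}(tert-butyl)dimethylsilane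
Conditions: CBr4, PPh3, CH2Cl2, −20 → 0 °C
Reagents that add atoms: carbon tetrabromide, BrC(Br)(Br)Br
Why: Appel bromination of a primary allylic alcohol proceeds by SN2 under neutral conditions, so the silyl ether and the trisubstituted alkene geometry should survive.

**Step 5**
Reactants: 6 {[(1R)-4-[(3E)-5-bromo-3-methylpent-3-en-1-yn-1-yl]-3,5,5-trimethylcyclohex-3-en-1-yl]oxy}(tert-butyl)dimethylsilane
Product: 7 [(2E)-5-[(4R)-4-[(tert-butyldimethylsilyl)oxy]-2,6,6-trimethylcyclohex-1-en-1-yl]-3-methylpent-2-en-4-yn-1-yl]triphenylphosphonium bromide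
Conditions: PPh3, EtOAc, rt, dark
Reagents that add atoms: triphenylphosphine, c1ccc(cc1)P(c1ccccc1)c1ccccc1
Why: SN2 quaternisation of triphenylphosphine by a primary allylic bromide should precipitate the Wittig salt from ethyl acetate.

**Step 6**
Reactants: 7 [(2E)-5-[(4R)-4-[(tert-butyldimethylsilyl)oxy]-2,6,6-trimethylcyclohex-1-en-1-yl]-3-methylpent-2-en-4-yn-1-yl]triphenylphosphonium bromide; 8 (2E,4E,6E)-2,7-dimethylocta-2,4,6-trienedial (C10-dialdehyde)
Product: 9 (2E,4E,6E,8E,10E)-13-[(4R)-4-[(tert-butyldimethylsilyl)oxy]-2,6,6-trimethylcyclohex-1-en-1-yl]-2,7,11-trimethyltrideca-2,4,6,8,10-pentaen-12-ynal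
Conditions: 8 (2 equiv), NaOMe, MeOH/CH2Cl2, 0 °C → rt; then heptane, 80 °C, dark
Reagents that add atoms: none
Why: Wittig olefination of the semi-stabilised allylic ylide with an excess of the symmetrical dialdehyde should give mono-condensation at C11=C12, and the hindered 11Z isomer formed alongside should relax thermally to the all-E aldehyde without equilibrating the 9E bond.

**Step 7**
Reactants: 9 (2E,4E,6E,8E,10E)-13-[(4R)-4-[(tert-butyldimethylsilyl)oxy]-2,6,6-trimethylcyclohex-1-en-1-yl]-2,7,11-trimethyltrideca-2,4,6,8,10-pentaen-12-ynal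
Product: 10 tert-butyl{[(1R)-4-[(3E,5E,7E,9E,11E,13E)-14-iodo-3,7,12-trimethyltetradeca-3,5,7,9,11,13-hexaen-1-yn-1-yl]-3,5,5-trimethylcyclohex-3-en-1-yl]oxy}dimethylsilane
Conditions: CrCl2, CHI3, THF/dioxane, 0 °C → rt, dark
Reagents that add atoms: iodoform, IC(I)I
Why: Takai olefination adds the iodomethylene carbon (C11') to the aldehyde through a gem-dichromium carbenoid, and anti-elimination from the β-oxido chromium intermediate should give the E-alkenyl iodide while the silyl ether, alkyne and polyene are left alone.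

**Step 8**
Reactants: 11 (3E)-4-[(1R)-2,6,6-trimethylcyclohex-2-en-1-yl]but-3-en-2-one ((R)-α-ionone)
Product: 13 (6R)-6-[(1E)-but-1-en-3-yn-1-yl]-1,5,5-trimethylcyclohex-1-ene, via dienyl diethyl phosphate 12 (not isolated)
Conditions: LDA, THF, −78 °C; ClP(O)(OEt)2, −78 °C → rt; then LDA (2.3 equiv), THF, −78 °C → rt; H2O
Reagents that add atoms: none
Why: Kinetic deprotonation at the methyl group, O-phosphorylation and LDA-induced elimination of phosphate (the enol phosphate route from a methyl ketone to a terminal alkyne) should give the enyne, with the ring C–H at the stereocentre shielded by the gem-dimethyl group so that its configuration is kept.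

**Step 9**
Reactants: 13 (6R)-6-[(1E)-but-1-en-3-yn-1-yl]-1,5,5-trimethylcyclohex-1-ene
Product: 14 (4R)-4-[(1E)-but-1-en-3-yn-1-yl]-3,5,5-trimethylcyclohex-2-en-1-one
Conditions: Rh2(cap)4 (1 mol%), t-BuOOH (70% aq.), (CH2Cl)2, 40 °C
Reagents that add atoms: tert-butyl hydroperoxide, CC(C)(C)OO
Why: Dirhodium/TBHP allylic C–H oxidation (H-abstraction by t-BuOO•, then collapse of the mixed peroxide) should convert the ring CH2 next to the trisubstituted alkene into the enone, as in the oxidation of α-ionone to 3-oxo-α-ionone, and the base-free conditions protect the now γ-acidic stereocentre.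

**Step 10**
Reactants: 14 (4R)-4-[(1E)-but-1-en-3-yn-1-yl]-3,5,5-trimethylcyclohex-2-en-1-one
Product: 15 (1R,4R)-4-[(1E)-but-1-en-3-yn-1-yl]-3,5,5-trimethylcyclohex-2-en-1-ol
Conditions: (S)-Me-CBS (0.2 equiv), catecholborane, toluene, −78 °C; then aq. NaHCO3
Reagents that add atoms: none
Why: Corey–Bakshi–Shibata reduction under reagent control, with the alkenyl arm of the enone as the large group, should deliver hydride to the face that gives the (1R)-carbinol trans to the C4 side chain, and catecholborane at −78 °C does not hydroborate the alkyne or alkenes.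

**Step 11**
Reactants: 15 (1R,4R)-4-[(1E)-but-1-en-3-yn-1-yl]-3,5,5-trimethylcyclohex-2-en-1-ol
Product: 16 tert-butyl{[(1R,4R)-4-[(1E)-but-1-en-3-yn-1-yl]-3,5,5-trimethylcyclohex-2-en-1-yl]oxy}dimethylsilane
Conditions: TBSCl, imidazole, DMF, 0 °C → rt
Reagents that add atoms: tert-butyldimethylsilyl chloride, CC(C)(C)[Si](C)(C)Cl
Why: Standard silylation of the secondary allylic alcohol removes the only proton source that would quench the alkenylalane of the next step and leaves both stereocentres untouched.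

**Step 12**
Reactants: 16 tert-butyl{[(1R,4R)-4-[(1E)-but-1-en-3-yn-1-yl]-3,5,5-trimethylcyclohex-2-en-1-yl]oxy}dimethylsilane; 10 tert-butyl{[(1R)-4-[(3E,5E,7E,9E,11E,13E)-14-iodo-3,7,12-trimethyltetradeca-3,5,7,9,11,13-hexaen-1-yn-1-yl]-3,5,5-trimethylcyclohex-3-en-1-yl]oxy}dimethylsilane
Product: 18 (3R,3'R,6'R)-3,3'-bis[(tert-butyldimethylsilyl)oxy]-7,8-didehydro-β,ε-carotene, via dienyl dimethylalane 17 (not isolated)
Conditions: Me3Al (2 equiv), Cp2ZrCl2 (20 mol%), (CH2Cl)2, rt; volatiles removed; then 10, Pd2(dba)3 (2.5 mol%), P(2-furyl)3 (10 mol%), ZnCl2 (0.3 equiv), THF, rt, dark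
Reagents that add atoms: trimethylaluminium, C[Al](C)C
Why: A methylzirconocene species generated from Me3Al/Cp2ZrCl2 should add Me and metal syn across the terminal C9'≡C10' alkyne, placing the C19' methyl on C9' and aluminium on C10' to give the E-dienylalane 17; Pd(0) then inserts into the C11'–I bond of 10, the alkenyl group is relayed Al → Zn → Pd, and reductive elimination forms the C10'–C11' bond with retention at both alkenyl carbons. The closest known reaction type is the tandem Zr-catalysed carboalumination / Pd–Zn-catalysed alkenyl–alkenyl (Negishi) coupling used to forge the analogous C10–C11 bond of β-ionone-derived retinoids and carotenoids. No ring is closed and no stereocentre is created; the three ring stereocentres are spectators, and the new stereo-element, the E-C9'=C10' bond, is fixed by the syn mode of carbometalation. Regioselectivity (Al on the terminal carbon) is secured by the terminal, conjugated alkyne of 16. Chemoselectivity against the C7≡C8 alkyne of 10 is secured because that alkyne is internal and flanked by the tetrasubstituted ring alkene and C9, and because carbometalation is complete, excess Me3Al removed and the medium switched to THF (which shuts carboalumination down) before 10 is added. The two silyl ethers prevent protonolysis of 17, and this single operation delivers the full C40 skeleton with all ten chain unsaturations in place.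

**Step 13**
Reactants: 18 (3R,3'R,6'R)-3,3'-bis[(tert-butyldimethylsilyl)oxy]-7,8-didehydro-β,ε-carotene
Product: 19 (3R,3'R,6'R)-7,8-didehydro-β,ε-carotene-3,3'-diol (monadoxanthin, CNP0232536.1)
Conditions: TBAF, THF, 0 °C → rt, dark, argon
Reagents that add atoms: none
Why: Fluoride-mediated desilylation should cleave both secondary TBS ethers under non-acidic conditions, which matters because the allylic 3'-hydroxy ε-ring and the polyene are acid-labile, and no stereocentre or double bond is affected.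

**Compound list**
1 | (4R,6R)-4-hydroxy-2,2,6-trimethylcyclohexan-1-one (actinol) | O=C1[C@H](C)C[C@@H](O)CC1(C)C | starting material
2 | (4R,6R)-4-[(tert-butyldimethylsilyl)oxy]-2,2,6-trimethylcyclohexan-1-one | O=C1[C@H](C)C[C@@H](O[Si](C)(C)C(C)(C)C)CC1(C)C | intermediate
3 | (4R)-4-[(tert-butyldimethylsilyl)oxy]-2,6,6-trimethylcyclohex-1-en-1-yl trifluoromethanesulfonate | O=S(=O)(OC1=C(C)C[C@@H](O[Si](C)(C)C(C)(C)C)CC1(C)C)C(F)(F)F | intermediate
4 | (2E)-3-methylpent-2-en-4-yn-1-ol | C#C/C(C)=C/CO | starting material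
5 | (2E)-5-[(4R)-4-[(tert-butyldimethylsilyl)oxy]-2,6,6-trimethylcyclohex-1-en-1-yl]-3-methylpent-2-en-4-yn-1-ol | OC/C=C(C)/C#CC1=C(C)C[C@@H](O[Si](C)(C)C(C)(C)C)CC1(C)C | intermediate
6 | {[(1R)-4-[(3E)-5-bromo-3-methylpent-3-en-1-yn-1-yl]-3,5,5-trimethylcyclohex-3-en-1-yl]oxy}(tert-butyl)dimethylsilane | BrC/C=C(C)/C#CC1=C(C)C[C@@H](O[Si](C)(C)C(C)(C)C)CC1(C)C | intermediate
7 | [(2E)-5-[(4R)-4-[(tert-butyldimethylsilyl)oxy]-2,6,6-trimethylcyclohex-1-en-1-yl]-3-methylpent-2-en-4-yn-1-yl]triphenylphosphonium bromide | [Br-].c1ccccc1[P+](c1ccccc1)(c1ccccc1)C/C=C(C)/C#CC1=C(C)C[C@@H](O[Si](C)(C)C(C)(C)C)CC1(C)C | intermediate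
8 | (2E,4E,6E)-2,7-dimethylocta-2,4,6-trienedial (C10-dialdehyde) | O=C/C(C)=C/C=C/C=C(C)/C=O | starting material
9 | (2E,4E,6E,8E,10E)-13-[(4R)-4-[(tert-butyldimethylsilyl)oxy]-2,6,6-trimethylcyclohex-1-en-1-yl]-2,7,11-trimethyltrideca-2,4,6,8,10-pentaen-12-ynal | O=C/C(C)=C/C=C/C=C(C)/C=C/C=C(\C)C#CC1=C(C)C[C@@H](O[Si](C)(C)C(C)(C)C)CC1(C)C | intermediate
10 | tert-butyl{[(1R)-4-[(3E,5E,7E,9E,11E,13E)-14-iodo-3,7,12-trimethyltetradeca-3,5,7,9,11,13-hexaen-1-yn-1-yl]-3,5,5-trimethylcyclohex-3-en-1-yl]oxy}dimethylsilane | I/C=C/C(C)=C/C=C/C=C(C)/C=C/C=C(\C)C#CC1=C(C)C[C@@H](O[Si](C)(C)C(C)(C)C)CC1(C)C | intermediate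
11 | (3E)-4-[(1R)-2,6,6-trimethylcyclohex-2-en-1-yl]but-3-en-2-one ((R)-α-ionone) | CC1=CCCC(C)(C)[C@H]1/C=C/C(C)=O | starting material
12 | diethyl (3E)-4-[(1R)-2,6,6-trimethylcyclohex-2-en-1-yl]buta-1,3-dien-2-yl phosphate | CC1=CCCC(C)(C)[C@H]1/C=C/C(=C)OP(=O)(OCC)OCC | intermediate
13 | (6R)-6-[(1E)-but-1-en-3-yn-1-yl]-1,5,5-trimethylcyclohex-1-ene | CC1=CCCC(C)(C)[C@H]1/C=C/C#C | intermediate
14 | (4R)-4-[(1E)-but-1-en-3-yn-1-yl]-3,5,5-trimethylcyclohex-2-en-1-one | CC1=CC(=O)CC(C)(C)[C@H]1/C=C/C#C | intermediate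
15 | (1R,4R)-4-[(1E)-but-1-en-3-yn-1-yl]-3,5,5-trimethylcyclohex-2-en-1-ol | CC1=C[C@H](O)CC(C)(C)[C@H]1/C=C/C#C | intermediate
16 | tert-butyl{[(1R,4R)-4-[(1E)-but-1-en-3-yn-1-yl]-3,5,5-trimethylcyclohex-2-en-1-yl]oxy}dimethylsilane | CC1=C[C@H](O[Si](C)(C)C(C)(C)C)CC(C)(C)[C@H]1/C=C/C#C | intermediate
17 | [(1E,3E)-4-[(1R,4R)-4-[(tert-butyldimethylsilyl)oxy]-2,6,6-trimethylcyclohex-2-en-1-yl]-2-methylbuta-1,3-dien-1-yl]dimethylalumane | CC1=C[C@H](O[Si](C)(C)C(C)(C)C)CC(C)(C)[C@H]1/C=C/C(C)=C/[Al](C)C | intermediate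
18 | (3R,3'R,6'R)-3,3'-bis[(tert-butyldimethylsilyl)oxy]-7,8-didehydro-β,ε-carotene | CC1=C[C@H](O[Si](C)(C)C(C)(C)C)CC(C)(C)[C@H]1/C=C/C(C)=C/C=C/C(C)=C/C=C/C=C(C)/C=C/C=C(\C)C#CC1=C(C)C[C@@H](O[Si](C)(C)C(C)(C)C)CC1(C)C | intermediate
19 | (3R,3'R,6'R)-7,8-didehydro-β,ε-carotene-3,3'-diol (monadoxanthin, CNP0232536.1) | CC1=C[C@H](O)CC(C)(C)[C@H]1/C=C/C(C)=C/C=C/C(C)=C/C=C/C=C(C)/C=C/C=C(\C)C#CC1=C(C)C[C@@H](O)CC1(C)C | target

**Step count and risks**
Total step count: 13 (steps 1–7 for the C26 iodide, steps 8–11 for the C13 enyne, steps 12–13 for union and deprotection).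
Longest linear sequence: 9 steps (1 → 2 → 3 → 5 → 6 → 7 → 9 → 10 → 18 → 19).

Steps most likely to fail:

1. Step 12. The alkenylalane may be lost by protodealumination or incomplete Al → Zn → Pd transfer, and the hexaenynyl iodide may isomerise or decompose in the Lewis-acidic Al/Zn medium before it couples. The fallback reverses the polarity and uses a neutral Stille coupling; it sets out from 16 and 9 and returns at 18. Enyne 16 would be methylaluminated as before and the alane 17 quenched with iodine (THF, −30 °C) to give the dienyl iodide tert-butyl{[(1R,4R)-4-[(1E,3E)-4-iodo-3-methylbuta-1,3-dien-1-yl]-3,5,5-trimethylcyclohex-2-en-1-yl]oxy}dimethylsilane F1. Aldehyde 9 would be converted by a Takai-type stannyl-olefination (CrCl2, Bu3SnCHBr2, LiI, THF/DMF) into the alkenylstannane tributyl[(1E,3E,5E,7E,9E,11E)-14-[(4R)-4-[(tert-butyldimethylsilyl)oxy]-2,6,6-trimethylcyclohex-1-en-1-yl]-3,8,12-trimethyltetradeca-1,3,5,7,9,11-hexaen-13-yn-1-yl]stannane F2. Stille coupling of the two (Pd2(dba)3, AsPh3, NMP, rt, dark) should then give 18.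

2. Step 9. Hydrogen abstraction may occur at the doubly allylic ring C–H, or peroxy radicals may add to the conjugated enyne, giving over-oxidation instead of clean ketone formation at the ring CH2. The fallback installs the oxygen before the alkyne exists; it sets out from 11 and returns at 16, bypassing 13–15.
   - (R)-α-Ionone would be ketalised ((TMSOCH2)2, TMSOTf cat., CH2Cl2, −78 °C) to 2-methyl-2-{(E)-2-[(1R)-2,6,6-trimethylcyclohex-2-en-1-yl]ethenyl}-1,3-dioxolane F3.
   - Allylic oxidation of this ketal (t-BuOOH, aq. NaOCl, MeCN, 0 °C) should give (4R)-3,5,5-trimethyl-4-[(E)-2-(2-methyl-1,3-dioxolan-2-yl)ethenyl]cyclohex-2-en-1-one F4.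
   - CBS reduction as in step 10 should give (1R,4R)-3,5,5-trimethyl-4-[(E)-2-(2-methyl-1,3-dioxolan-2-yl)ethenyl]cyclohex-2-en-1-ol F5.
   - Mild deketalisation (PPTS, acetone/H2O, rt) should give (3E)-4-[(1R,4R)-4-hydroxy-2,6,6-trimethylcyclohex-2-en-1-yl]but-3-en-2-one F6.
   - Silylation (TBSCl, imidazole, DMF) should give (3E)-4-[(1R,4R)-4-[(tert-butyldimethylsilyl)oxy]-2,6,6-trimethylcyclohex-2-en-1-yl]but-3-en-2-one F7.
   - The step 8 protocol (LDA; ClP(O)(OEt)2; LDA) should pass through diethyl (3E)-4-[(1R,4R)-4-[(tert-butyldimethylsilyl)oxy]-2,6,6-trimethylcyclohex-2-en-1-yl]buta-1,3-dien-2-yl phosphate F8, not isolated, to 16.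

3. Step 10. Facial selectivity may be poor if the substrate's own preference opposes the catalyst.

**Further compounds**
F1 | step 12 | tert-butyl{[(1R,4R)-4-[(1E,3E)-4-iodo-3-methylbuta-1,3-dien-1-yl]-3,5,5-trimethylcyclohex-2-en-1-yl]oxy}dimethylsilane | CC1=C[C@H](O[Si](C)(C)C(C)(C)C)CC(C)(C)[C@H]1/C=C/C(C)=C/I
F2 | step 12 | tributyl[(1E,3E,5E,7E,9E,11E)-14-[(4R)-4-[(tert-butyldimethylsilyl)oxy]-2,6,6-trimethylcyclohex-1-en-1-yl]-3,8,12-trimethyltetradeca-1,3,5,7,9,11-hexaen-13-yn-1-yl]stannane | CCCC[Sn](CCCC)(CCCC)/C=C/C(C)=C/C=C/C=C(C)/C=C/C=C(\C)C#CC1=C(C)C[C@@H](O[Si](C)(C)C(C)(C)C)CC1(C)C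
F3 | step 9 | 2-methyl-2-{(E)-2-[(1R)-2,6,6-trimethylcyclohex-2-en-1-yl]ethenyl}-1,3-dioxolane | CC1=CCCC(C)(C)[C@H]1/C=C/C1(C)OCCO1
F4 | step 9 | (4R)-3,5,5-trimethyl-4-[(E)-2-(2-methyl-1,3-dioxolan-2-yl)ethenyl]cyclohex-2-en-1-one | CC1=CC(=O)CC(C)(C)[C@H]1/C=C/C1(C)OCCO1
F5 | step 9 | (1R,4R)-3,5,5-trimethyl-4-[(E)-2-(2-methyl-1,3-dioxolan-2-yl)ethenyl]cyclohex-2-en-1-ol | CC1=C[C@H](O)CC(C)(C)[C@H]1/C=C/C1(C)OCCO1
F6 | step 9 | (3E)-4-[(1R,4R)-4-hydroxy-2,6,6-trimethylcyclohex-2-en-1-yl]but-3-en-2-one | CC1=C[C@H](O)CC(C)(C)[C@H]1/C=C/C(C)=O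
F7 | step 9 | (3E)-4-[(1R,4R)-4-[(tert-butyldimethylsilyl)oxy]-2,6,6-trimethylcyclohex-2-en-1-yl]but-3-en-2-one | CC1=C[C@H](O[Si](C)(C)C(C)(C)C)CC(C)(C)[C@H]1/C=C/C(C)=O
F8 | step 9 | diethyl (3E)-4-[(1R,4R)-4-[(tert-butyldimethylsilyl)oxy]-2,6,6-trimethylcyclohex-2-en-1-yl]buta-1,3-dien-2-yl phosphate | CC1=C[C@H](O[Si](C)(C)C(C)(C)C)CC(C)(C)[C@H]1/C=C/C(=C)OP(=O)(OCC)OCC
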